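**Numbering used throughout:** 1 3-bromo-5-methoxyphenol; 2 its TIPS ether; 3 oxirane; 4 the aryllithium from 2; 5 the 2-arylethanol; 6 the arylacetaldehyde; 7 undec-10-en-1-ol; 8 its TBS ether; 9 acetyl bromide; 10 the racemic 1-bromoalkyl acetate; 11 the bis-silylated (R)-acetate; 12 the target.

## Analysis of the target

The target 12 is (2R)-13-hydroxy-1-(3-hydroxy-5-methoxyphenyl)tridecan-2-yl acetate: a benzene ring with a methoxy group at C3', a free phenol at C5' and, at C1', an unbranched C13 chain running from the benzylic C1H2 to C13H2OH. There is no ring to build other than the arene, which can be bought. The only stereocentre is C2, which is (R) and already carries the O-acetyl group; with no second stereocentre there is no substrate bias, so the absolute configuration must come wholly from a reagent or catalyst. The feature that shapes the route is the unit C1–C2(OAc)–C3: C2 is the carbinol carbon of an ester of a dialkyl carbinol, and both of its carbon substituents begin with a methylene group (C1H2–aryl and C3H2 of the C3–C13 undecamethylene segment). These two groups are similar in size, which is where asymmetric ketone reduction by small-molecule catalysts and lipase resolution discriminate poorly. The second difficulty is chemoselectivity among three oxygens: the acetyl group sits on the secondary oxygen at C2, the least reactive of the three, while the primary hydroxyl at C13 and the phenol at C5' are free, so acetylation of a triol cannot be the end game. Sensitive groups are the acetate (base, nucleophiles, transesterification) and the electron-rich resorcinol-type ring (electrophiles, oxidants). The skeleton is simple; the problem is to create C2 as one enantiomer with its acetate in place in few steps.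

## Retrosynthetic reasoning

**12 ⇒ 11 (two O–Si bonds).** The phenol at C5' and the primary hydroxyl at C13 are unmasked last from silyl ethers. Silicon is chosen because buffered fluoride cleaves both Si–O bonds without touching the C2 acetate. The phenol carries the bulkier triisopropylsilyl group, which must survive an organolithium, an acyl bromide and a phosphate base. The primary alcohol carries tert-butyldimethylsilyl.

**11 ⇒ 6 + 9 + 8 (C2–C3 bond and the acetyl–O bond on C2).** This is the key disconnection. C2 becomes the carbonyl carbon of arylacetaldehyde 6 and the acetyl group comes from 9. C3–C13 come from alkene 8: C3 is its terminal olefinic carbon and C4 receives a hydrogen from a hydrosilane. In the forward sense 6 and 9 give the racemic 1-bromoalkyl acetate 10, and a chiral nickel catalyst couples 10 with 8 enantioconvergently. The cut is made at C2–C3 rather than at C1–C2 or C1'–C1 for three reasons: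
- The stereocentre forms at a radical whose substituents are OAc, H and CH2Ar, which differ strongly, so the similarity of the two methylene groups in the product is irrelevant.
- The acetate arrives together with the stereocentre and never has to be placed selectively.
- Both carbon partners are one or two steps from commodity chemicals.

The forward reaction must funnel both enantiomers of 10 into (R)-11, add the nickel hydride to 8 with linear regiochemistry, and outrun loss of HBr from 10.

**6 ⇒ 5 ⇒ 2 + 3 (oxidation level at C2, then the C1'–C1 bond).** The aldehyde is taken back to primary alcohol 5. The bond between the arene and C1 is cut so that C1 and C2 come from oxirane 3 and the ring from aryl bromide 2 via aryllithium 4. The bromide is used because bromine–lithium exchange is fast and regiochemically unambiguous on this 1,3,5-pattern.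

**2 ⇒ 1 and 8 ⇒ 7 (O–Si bonds).** Both are plain silylations of commercial 3-bromo-5-methoxyphenol 1 and undec-10-en-1-ol 7.

## Alternatives that were turned down

**Alternative 1:** The textbook route cuts the C1'–C1 bond. Aryl bromide 2 would be metalated and added under copper catalysis to the enantiopure terminal epoxide tert-butyldimethyl({11-[(2R)-oxiran-2-yl]undecyl}oxy)silane A1, followed by O-acetylation to 11 and desilylation. It was turned down for these reasons:
- A1 has to come from hydrolytic kinetic resolution (Co–salen) of its racemate A2, which discards half of the material.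
- A2 needs a C13 terminal alkenol, two carbons longer than commercial 7, so the chain must be assembled first.
- The acetate is installed in a separate step.
- The count comes to about nine steps, with the stereocentre bought by resolution.

**Alternative 2:** An enzymatic route would reduce 13-hydroxy-1-(3-hydroxy-5-methoxyphenyl)tridecan-2-one A3 with a ketoreductase to (2R)-1-(3-hydroxy-5-methoxyphenyl)tridecane-2,13-diol A4. An enzyme can in principle distinguish the benzyl-type and alkyl sides of such a ketone where small-molecule catalysts cannot. It was turned down for these reasons: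
- A4 is a triol whose C2 hydroxyl is the least reactive, so the acetate cannot be placed without bringing protecting groups back.
- The step sets the stereocentre but builds no bond.
- A3 needs its own C–C bond-forming sequence.
- A ketone with two long substituents usually needs an engineered enzyme found by screening.

**Alternative 3:** A stereoconvergent acylation would subject the racemic alcohol 13-[(tert-butyldimethylsilyl)oxy]-1-[3-methoxy-5-(triisopropylsilyloxy)phenyl]tridecan-2-ol A5 to dynamic kinetic resolution (ruthenium racemisation catalyst, lipase, isopropenyl acetate) to give 11 directly. It was turned down for these reasons: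
- Lipases that work in such resolutions need one small carbinol substituent (methyl- to ethyl-sized). At C2 of A5 both substituents are large (CH2Ar and a C11 chain), so slow acylation and low enantioselectivity are expected.
- A5 would need a five- to six-step synthesis that forms the same C–C bonds without stereocontrol, so nothing is gained over the chosen route.

Key step: step 5

## Route

Assumption: the enantiomer of the bis(oxazoline) ligand that delivers the (R)-ester is assigned by analogy with the reaction class and would be confirmed by chiral HPLC in a first run; both ligand enantiomers are equally accessible.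

Step 1
Reactants: 1 3-bromo-5-methoxyphenol
Product: 2 (3-bromo-5-methoxyphenoxy)triisopropylsilane
Conditions: TIPSCl, imidazole, DMF, rt
Reagents that add atoms: chlorotriisopropylsilane (TIPSCl), CC(C)[Si](Cl)(C(C)C)C(C)C
Why: Standard O-silylation of a phenol; the bulky aryl TIPS ether should tolerate the organolithium, acyl bromide and phosphate base used later.

Step 2
Reactants: 2 (3-bromo-5-methoxyphenoxy)triisopropylsilane; 3 oxirane
Product: 5 2-[3-methoxy-5-(triisopropylsilyloxy)phenyl]ethan-1-ol, via aryllithium 4 (not isolated)
Conditions: n-BuLi, THF, −78 °C; then 3 (solution in THF, excess), −78 → 0 °C; H2O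
Reagents that add atoms: none
Why: Bromine–lithium exchange is faster than ortho-metalation next to OMe or OTIPS, and the aryllithium opens the unhindered epoxide by SN2 attack to form the C1'–C1 bond; a meta-silyloxy group cannot undergo anionic silyl migration.

Step 3
Reactants: 5 2-[3-methoxy-5-(triisopropylsilyloxy)phenyl]ethan-1-ol
Product: 6 2-[3-methoxy-5-(triisopropylsilyloxy)phenyl]acetaldehyde
Conditions: Dess–Martin periodinane, CH2Cl2, 0 °C → rt; Na2S2O3/NaHCO3 work-up; used crude
Reagents that add atoms: none
Why: Dess–Martin oxidation is a mild, near-neutral conversion of a 2-arylethanol into the arylacetaldehyde without over-oxidation; the enolisable aldehyde is not chromatographed but carried directly into step 5.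

Step 4
Reactants: 7 undec-10-en-1-ol
Product: 8 tert-butyldimethyl(undec-10-en-1-yloxy)silane
Conditions: TBSCl, imidazole, CH2Cl2, rt
Reagents that add atoms: tert-butylchlorodimethylsilane (TBSCl), CC(C)(C)[Si](C)(C)Cl
Why: Standard silylation of a primary alcohol; the free hydroxyl would otherwise intercept the highly electrophilic bromo ester of step 5.

Step 5
Reactants: 6 2-[3-methoxy-5-(triisopropylsilyloxy)phenyl]acetaldehyde; 8 tert-butyldimethyl(undec-10-en-1-yloxy)silane; 9 acetyl bromide
Product: 11 (2R)-13-[(tert-butyldimethylsilyl)oxy]-1-[3-methoxy-5-(triisopropylsilyloxy)phenyl]tridecan-2-yl acetate, via racemic bromo ester 10 (not isolated)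
Conditions: 9 (1.05 equiv), CH2Cl2, −20 → 0 °C, volatiles removed; then 8, NiBr2·glyme (10 mol %), C2-symmetric bis(oxazoline) L* (12 mol %, enantiomer giving (R)), (EtO)2MeSiH, K3PO4·H2O, Et2O/DMA, 0 °C → rt
Reagents that add atoms: none
Why: Carbonyl addition of 9 to 6 gives the 1-bromoalkyl acetate 10 as a racemate, so the acetyl group is placed on the C2 oxygen before any other hydroxyl exists in free form. A nickel hydride, formed from the Ni(II) bromide and the phosphate-activated hydrosilane, adds to the terminal alkene of 8 in the anti-Markovnikov sense (nickel at C3, hydrogen at C4) to give a primary alkylnickel(II) species. Low-valent nickel abstracts bromine from either enantiomer of 10 and generates the same planar α-acetoxyalkyl radical at C2, which is captured by the chiral alkylnickel complex; reductive elimination from Ni(III) forms the C2–C3 bond. The closest known reaction type is the nickel/bis(oxazoline)-catalysed enantioconvergent coupling of racemic α-haloalkyl esters, made in the flask from an aldehyde and an acyl bromide, with an olefin and a hydrosilane to give esters of dialkyl carbinols. No ring is closed. The C2 stereocentre is controlled by the catalyst alone: the C2-symmetric ligand and the nickel-bound acetate carbonyl fix the orientation of the radical, whose three substituents (OAc, H, CH2Ar) differ strongly, and the ligand enantiomer is chosen to give (R). The step needs enantioconvergence, linear regioselectivity and coupling faster than loss of HBr from 10 towards the aryl-conjugated enol acetate; the first two rest on the ligand and the unbiased terminal alkene, the last on the mild heterogeneous base and low temperature. Both silyl ethers, the aryl methyl ether and the new acetate should be inert to these conditions.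

Step 6
Reactants: 11 (2R)-13-[(tert-butyldimethylsilyl)oxy]-1-[3-methoxy-5-(triisopropylsilyloxy)phenyl]tridecan-2-yl acetate
Product: 12 (2R)-13-hydroxy-1-(3-hydroxy-5-methoxyphenyl)tridecan-2-yl acetate
Conditions: TBAF, AcOH (1:1, excess), THF, 0 °C → rt
Reagents that add atoms: none
Why: Fluoride-induced cleavage of both Si–O bonds; the acetic acid buffer keeps phenoxide and alkoxide protonated, so the C2 acetate should be neither hydrolysed nor transferred, and the meta-phenol and the remote C13 hydroxyl cannot reach it intramolecularly; the C2 stereocentre is not involved.

## Compound list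

1 | 3-bromo-5-methoxyphenol | COc1cc(O)cc(Br)c1 | starting material
2 | (3-bromo-5-methoxyphenoxy)triisopropylsilane | COc1cc(Br)cc(O[Si](C(C)C)(C(C)C)C(C)C)c1 | intermediate
3 | oxirane | C1CO1 | starting material
4 | [3-methoxy-5-(triisopropylsilyloxy)phenyl]lithium | [Li]c1cc(OC)cc(O[Si](C(C)C)(C(C)C)C(C)C)c1 | intermediate
5 | 2-[3-methoxy-5-(triisopropylsilyloxy)phenyl]ethan-1-ol | COc1cc(CCO)cc(O[Si](C(C)C)(C(C)C)C(C)C)c1 | intermediate
6 | 2-[3-methoxy-5-(triisopropylsilyloxy)phenyl]acetaldehyde | COc1cc(CC=O)cc(O[Si](C(C)C)(C(C)C)C(C)C)c1 | intermediate
7 | undec-10-en-1-ol | C=CCCCCCCCCCO | starting material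
8 | tert-butyldimethyl(undec-10-en-1-yloxy)silane | C=CCCCCCCCCCO[Si](C)(C)C(C)(C)C | intermediate
9 | acetyl bromide | CC(=O)Br | starting material
10 | racemic 1-bromo-2-[3-methoxy-5-(triisopropylsilyloxy)phenyl]ethyl acetate | COc1cc(CC(Br)OC(C)=O)cc(O[Si](C(C)C)(C(C)C)C(C)C)c1 | intermediate
11 | (2R)-13-[(tert-butyldimethylsilyl)oxy]-1-[3-methoxy-5-(triisopropylsilyloxy)phenyl]tridecan-2-yl acetate | COc1cc(C[C@@H](CCCCCCCCCCCO[Si](C)(C)C(C)(C)C)OC(C)=O)cc(O[Si](C(C)C)(C(C)C)C(C)C)c1 | intermediate
12 | (2R)-13-hydroxy-1-(3-hydroxy-5-methoxyphenyl)tridecan-2-yl acetate | COc1cc(O)cc(C[C@@H](CCCCCCCCCCCO)OC(C)=O)c1 | target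

## Step count and risk

Total step count: 6. Longest linear sequence: 5 steps (steps 1, 2, 3, 5, 6); step 4 is a one-step side branch.

**Step 5 (key step).** Three processes are most likely to go wrong:
- Loss of HBr from 10 across C1–C2, which is favoured by conjugation of the resulting enol acetate with the arene, may compete with radical generation.
- The acyloxy-stabilised electrophile 10 may attack the electron-rich ring of a second molecule.
- The small acetyl group may give weaker facial discrimination at nickel than bulkier acyl groups, eroding the enantiomeric excess.

The fallback abandons the coupling and builds C2 from the chiral pool, setting out from 2 and returning at 11. Compound 2 is lithiated to 4 as in step 2, and 4 opens commercial (S)-epichlorohydrin at its unsubstituted epoxide carbon (BF3·OEt2, THF, −78 °C) to give (2S)-1-chloro-3-[3-methoxy-5-(triisopropylsilyloxy)phenyl]propan-2-ol F1. NaH in THF closes this to (2S)-2-{[3-methoxy-5-(triisopropylsilyloxy)phenyl]methyl}oxirane F2; the stereocentre is not touched in either operation. Commercial 10-bromodecan-1-ol is silylated (TBSCl, imidazole) to [(10-bromodecyl)oxy](tert-butyl)dimethylsilane F3 and converted with magnesium in THF into {10-[(tert-butyldimethylsilyl)oxy]decyl}magnesium bromide F4. F4 opens F2 at its CH2 terminus under CuI catalysis (−30 °C) to give (2R)-13-[(tert-butyldimethylsilyl)oxy]-1-[3-methoxy-5-(triisopropylsilyloxy)phenyl]tridecan-2-ol F5. Acetylation of F5 (Ac2O, DMAP, Et3N, CH2Cl2) gives 11.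

**Step 2.** The aryllithium may couple with the 1-bromobutane formed in the exchange, or be protonated before it is captured by oxirane, which lowers conversion to 5. The fallback replaces organolithium chemistry by cross-coupling and hydroboration, setting out from 2 and returning at 5. Suzuki–Miyaura coupling of 2 with vinylboronic acid pinacol ester (Pd(dppf)Cl2, K3PO4, dioxane/H2O) gives (3-ethenyl-5-methoxyphenoxy)triisopropylsilane F6. Anti-Markovnikov hydroboration of F6 with 9-BBN and oxidation with NaBO3·4H2O gives 5.

**Step 3.** Acid-promoted enolisation of the arylacetaldehyde by the acetic acid released from the oxidant may lead to self-aldol condensation, and the aldehyde may oxidise in air on handling. The fallback unmasks the aldehyde hydrolytically instead of oxidatively, setting out from 2 and returning at 6. Suzuki–Miyaura coupling of 2 with commercial (E)-2-(2-ethoxyvinyl)-4,4,5,5-tetramethyl-1,3,2-dioxaborolane (Pd(dppf)Cl2, K3PO4, dioxane/H2O) gives the storable enol ether {3-[(E)-2-ethoxyethenyl]-5-methoxyphenoxy}triisopropylsilane F7. Brief hydrolysis of F7 (aqueous formic acid/CH2Cl2, rt) releases 6 immediately before step 5.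

**Step 6.** Partial loss or intermolecular transfer of the acetyl group may occur if the fluoride medium becomes basic, or cleavage of the primary silyl ether may be incomplete under buffered conditions. The fallback replaces the single fluoride operation by two orthogonal, non-basic unmaskings, setting out from 11 and returning at 12. Aqueous acid (AcOH/THF/H2O 3:1:1, 40 °C) removes only the primary silyl group to give (2R)-13-hydroxy-1-[3-methoxy-5-(triisopropylsilyloxy)phenyl]tridecan-2-yl acetate F8. Potassium hydrogen difluoride in methanol at rt, which cleaves phenolic silyl ethers and leaves carboxylic esters alone, then frees the phenol to give 12.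

## Further compounds

F1 | step 5 | (2S)-1-chloro-3-[3-methoxy-5-(triisopropylsilyloxy)phenyl]propan-2-ol | COc1cc(C[C@@H](CCl)O)cc(O[Si](C(C)C)(C(C)C)C(C)C)c1
F2 | step 5 | (2S)-2-{[3-methoxy-5-(triisopropylsilyloxy)phenyl]methyl}oxirane | COc1cc(C[C@H]2CO2)cc(O[Si](C(C)C)(C(C)C)C(C)C)c1
F3 | step 5 | [(10-bromodecyl)oxy](tert-butyl)dimethylsilane | BrCCCCCCCCCCO[Si](C)(C)C(C)(C)C
F4 | step 5 | {10-[(tert-butyldimethylsilyl)oxy]decyl}magnesium bromide | Br[Mg]CCCCCCCCCCO[Si](C)(C)C(C)(C)C
F5 | step 5 | (2R)-13-[(tert-butyldimethylsilyl)oxy]-1-[3-methoxy-5-(triisopropylsilyloxy)phenyl]tridecan-2-ol | COc1cc(C[C@@H](CCCCCCCCCCCO[Si](C)(C)C(C)(C)C)O)cc(O[Si](C(C)C)(C(C)C)C(C)C)c1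
F6 | step 2 | (3-ethenyl-5-methoxyphenoxy)triisopropylsilane | COc1cc(C=C)cc(O[Si](C(C)C)(C(C)C)C(C)C)c1
F7 | step 3 | {3-[(E)-2-ethoxyethenyl]-5-methoxyphenoxy}triisopropylsilane | CCO/C=C/c1cc(OC)cc(O[Si](C(C)C)(C(C)C)C(C)C)c1
F8 | step 6 | (2R)-13-hydroxy-1-[3-methoxy-5-(triisopropylsilyloxy)phenyl]tridecan-2-yl acetate | COc1cc(C[C@@H](CCCCCCCCCCCO)OC(C)=O)cc(O[Si](C(C)C)(C(C)C)C(C)C)c1
A1 | alternative 1 | tert-butyldimethyl({11-[(2R)-oxiran-2-yl]undecyl}oxy)silane | C1[C@@H](CCCCCCCCCCCO[Si](C)(C)C(C)(C)C)O1
A2 | alternative 1 | racemic tert-butyldimethyl{[11-(oxiran-2-yl)undecyl]oxy}silane | C1C(CCCCCCCCCCCO[Si](C)(C)C(C)(C)C)O1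
A3 | alternative 2 | 13-hydroxy-1-(3-hydroxy-5-methoxyphenyl)tridecan-2-one | COc1cc(O)cc(CC(=O)CCCCCCCCCCCO)c1
A4 | alternative 2 | (2R)-1-(3-hydroxy-5-methoxyphenyl)tridecane-2,13-diol | COc1cc(O)cc(C[C@@H](CCCCCCCCCCCO)O)c1
A5 | alternative 3 | racemic 13-[(tert-butyldimethylsilyl)oxy]-1-[3-methoxy-5-(triisopropylsilyloxy)phenyl]tridecan-2-ol | COc1cc(CC(O)CCCCCCCCCCCO[Si](C)(C)C(C)(C)C)cc(O[Si](C(C)C)(C(C)C)C(C)C)c1
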